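Retrosynthesis: the four O–CH3 bonds are cut first, then the C2=C3 unsaturation (back to a 2,3-dihydrobenzofuran), then the furan ring at C3a–C3 and O1–C2, leaving a phloretin-type 2,6-dihydroxyaryl ketone and an isoliquiritigenin-type chalcone.
Enabling feature: the furan ring (O1, C2, C3, C3a, C7a) is one free ring CH (C3a) and its neighbouring phenolic oxygen (O1 on C7a) of the phloretin A ring, laid across Cα (C3, carrying the 2,4-dihydroxybenzoyl group) and Cβ (C2, carrying the 4-hydroxyphenyl group) of the chalcone. The 4-hydroxyl of the C2 aryl ring is conjugated through C2 with C3, so oxidising that phenol places the radical on the carbon that must bond to C3a and makes C2 a quinone methide carbon for O1.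
Forward: the dihydrochalcone half (benzene ring and C7 acyl chain complete) comes from naringenin by 7,4′-di-O-methylation and alkaline ring-opening hydrogenation; the chalcone half, with its 4-hydroxyl deliberately left free, comes from a Claisen–Schmidt condensation.
The furan ring, the only ring made, arises in the anodic cross-coupling (C3a–C3 first, then O1–C2); a quinone then aromatises it and boron tribromide frees the phenols.
Stereochemistry: the target has none; C2 and C3 appear as a racemic trans pair in the key step and are erased by the dehydrogenation.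

Key step: step 4

Remark on the chemistry: the target has no stereocentre, so the requested single enantiomer is the achiral compound itself and no absolute stereocontrol is needed.

Step 1
Reactants: 1 (±)-naringenin [5,7-dihydroxy-2-(4-hydroxyphenyl)chroman-4-one]
Product: 2 (±)-5-hydroxy-7-methoxy-2-(4-methoxyphenyl)chroman-4-one (naringenin 7,4′-dimethyl ether)
Conditions: Me2SO4 (2.1 equiv), K2CO3 (2.2 equiv), acetone, rt
Reagents that add atoms: dimethyl sulfate, COS(=O)(=O)OC
Why: Williamson O-methylation under mild carbonate conditions should take the two acidic, non-chelated hydroxyls (7-OH, vinylogous to the carbonyl, and 4′-OH) and leave the 5-OH, which is held in a hydrogen bond to the C4 carbonyl; the stereocentre of 1 is untouched and is removed in step 2.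

Step 2
Reactants: 2 (±)-5-hydroxy-7-methoxy-2-(4-methoxyphenyl)chroman-4-one
Product: 4 1-(2,6-dihydroxy-4-methoxyphenyl)-3-(4-methoxyphenyl)propan-1-one (4,4′-di-O-methylphloretin), via ring-opened chalcone 3 (not isolated)
Conditions: H2 (1 atm), 10% Pd/C, 2 M aq KOH/EtOH, rt; then aq HCl to pH 3
Reagents that add atoms: none
Why: Alkaline catalytic hydrogenation of a flavanone to a dihydrochalcone: hydroxide opens the pyranone ring by E1cB (retro-oxa-Michael) to the chalcone phenolate 3, whose C=C is hydrogenated over palladium while the aryl ketone (a vinylogous carboxylate in the phenolate) and the aryl ethers stay intact, and the ring opening removes the only stereocentre.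

Step 3
Reactants: 5 1-(2,4-dimethoxyphenyl)ethanone (2′,4′-dimethoxyacetophenone); 6 4-hydroxybenzaldehyde
Product: 7 (E)-1-(2,4-dimethoxyphenyl)-3-(4-hydroxyphenyl)prop-2-en-1-one (4-hydroxy-2′,4′-dimethoxychalcone)
Conditions: KOH (50% aq, 4 equiv), EtOH, rt → 50 °C; then aq HCl
Reagents that add atoms: none
Why: Claisen–Schmidt (crossed aldol) condensation: the enolate of 5 adds to the non-enolisable aldehyde 6 and E1cB dehydration gives the conjugated (E)-enone under thermodynamic control, the excess of hydroxide compensating for the lower electrophilicity of the phenolate form of 6.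

Step 4
Reactants: 4 1-(2,6-dihydroxy-4-methoxyphenyl)-3-(4-methoxyphenyl)propan-1-one; 7 (E)-1-(2,4-dimethoxyphenyl)-3-(4-hydroxyphenyl)prop-2-en-1-one
Product: 9 (±)-trans-1-[3-(2,4-dimethoxybenzoyl)-6-hydroxy-2-(4-hydroxyphenyl)-4-methoxy-2,3-dihydro-1-benzofuran-7-yl]-3-(4-methoxyphenyl)propan-1-one (2S*,3S* racemate; the 2S,3S enantiomer is drawn), via p-quinone methide 8 (not isolated)
Conditions: graphite anode/Pt cathode, undivided cell, constant current (about 2 mA cm−2, about 2.2 F per mol of 7), nBu4NBF4 (0.1 M), HFIP/CH2Cl2 (4:1), rt; 4 (3 equiv), 7 (1 equiv) added slowly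
Reagents that add atoms: none
Why: Proposed new method: anodic one-electron oxidation of the free 4-hydroxyl of chalcone 7 should give a phenoxyl radical that carries much of its spin on Cα (an α-keto radical vinylogous to the oxygen); this electrophilic carbon is captured by the most nucleophilic arene carbon in the cell, the ring CH of 4 flanked by OH and OMe, and loss of a second electron and a proton rearomatises that ring, forms C3a–C3 and leaves p-quinone methide 8. The closest known reaction types are the oxidative 8–5′ coupling of 4-hydroxycinnamoyl phenols to phenylcoumarans (silver(I) oxide, peroxidase or anode) and the anodic dehydrogenative phenol–arene cross-coupling in HFIP. The furan ring then closes by 5-exo-trig conjugate addition of the adjacent phenolic oxygen to the exocyclic methide carbon of 8 (O1–C2), which restores the 4-hydroxyphenyl ring. C2 and C3 are formed as a racemic pair whose trans arrangement of aryl and aroyl groups is the thermodynamic one, reachable because C3 is enolisable and the closure is reversible, and both centres disappear in step 5. The step needs cross-coupling over homo-coupling, bond formation at Cα and not at the ortho carbons or the oxygen of the chalcone phenol, and closure by one oxygen only: an excess of 4 with slow addition of 7 in radical-stabilising, non-nucleophilic HFIP serves the first, the spin distribution of the 4-oxycinnamoyl radical and the fast intramolecular capture of 8 the second, and the methyl ether on the oxygen para to the acyl group of 4, whose two ring CH positions are mirror-equivalent, the third. Whichever phenol is discharged first, the same C–C bond should result, because it joins the site of highest spin density of one partner to the most nucleophilic carbon of the other, whereas a chalcone with an etherified 4-oxygen would be a polarity-mismatched acceptor and would leave 4 to dimerise.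

Step 5
Reactants: 9 (±)-trans-1-[3-(2,4-dimethoxybenzoyl)-6-hydroxy-2-(4-hydroxyphenyl)-4-methoxy-2,3-dihydro-1-benzofuran-7-yl]-3-(4-methoxyphenyl)propan-1-one
Product: 10 1-[3-(2,4-dimethoxybenzoyl)-6-hydroxy-2-(4-hydroxyphenyl)-4-methoxy-1-benzofuran-7-yl]-3-(4-methoxyphenyl)propan-1-one
Conditions: DDQ (1.1 equiv), 1,4-dioxane, rt → 50 °C
Reagents that add atoms: none
Why: Quinone dehydrogenation (DDQ aromatisation of a 2-aryl-2,3-dihydrobenzofuran): oxidation at the 4-hydroxybenzylic, oxygen-bearing C2–H gives a quinone methide/oxocarbenium species that loses the acidic C3–H next to the aroyl carbonyl to form the aromatic furan, this position being far more hydridic than the saturated chain of the C7 acyl group, and both stereocentres vanish.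

Step 6
Reactants: 10 1-[3-(2,4-dimethoxybenzoyl)-6-hydroxy-2-(4-hydroxyphenyl)-4-methoxy-1-benzofuran-7-yl]-3-(4-methoxyphenyl)propan-1-one
Product: 11 1-[3-(2,4-dihydroxybenzoyl)-4,6-dihydroxy-2-(4-hydroxyphenyl)-1-benzofuran-7-yl]-3-(4-hydroxyphenyl)propan-1-one (CNP0181782.0)
Conditions: BBr3 (12 equiv), CH2Cl2, −78 °C → rt; then ice-water
Reagents that add atoms: none
Why: Boron tribromide demethylation of aryl methyl ethers: coordination of boron to each ether oxygen followed by bromide attack at methyl should free the four remaining phenols, while the two ketones, the benzofuran and the hydroxyls already free only form borates that are hydrolysed on work-up, and no stereocentre is involved.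

Compound list
1 | (±)-naringenin | O=C1CC(c2ccc(O)cc2)Oc2cc(O)cc(O)c21 | starting material
2 | (±)-5-hydroxy-7-methoxy-2-(4-methoxyphenyl)chroman-4-one | COc1ccc(C2CC(=O)c3c(O)cc(OC)cc3O2)cc1 | intermediate
3 | (E)-1-(2,6-dihydroxy-4-methoxyphenyl)-3-(4-methoxyphenyl)prop-2-en-1-one | COc1ccc(/C=C/C(=O)c2c(O)cc(OC)cc2O)cc1 | intermediate (not isolated)
4 | 1-(2,6-dihydroxy-4-methoxyphenyl)-3-(4-methoxyphenyl)propan-1-one | COc1ccc(CCC(=O)c2c(O)cc(OC)cc2O)cc1 | intermediate
5 | 1-(2,4-dimethoxyphenyl)ethanone | CC(=O)c1ccc(OC)cc1OC | starting material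
6 | 4-hydroxybenzaldehyde | O=Cc1ccc(O)cc1 | starting material
7 | (E)-1-(2,4-dimethoxyphenyl)-3-(4-hydroxyphenyl)prop-2-en-1-one | COc1ccc(C(=O)/C=C/c2ccc(O)cc2)c(OC)c1 | intermediate
8 | (±)-p-quinone methide: 1-{3-[1-(2,4-dimethoxyphenyl)-1-oxo-3-(4-oxocyclohexa-2,5-dien-1-ylidene)propan-2-yl]-2,6-dihydroxy-4-methoxyphenyl}-3-(4-methoxyphenyl)propan-1-one | COc1ccc(CCC(=O)c2c(O)cc(OC)c(C(C=C3C=CC(=O)C=C3)C(=O)c3ccc(OC)cc3OC)c2O)cc1 | intermediate (not isolated)
9 | (±)-trans-1-[3-(2,4-dimethoxybenzoyl)-6-hydroxy-2-(4-hydroxyphenyl)-4-methoxy-2,3-dihydro-1-benzofuran-7-yl]-3-(4-methoxyphenyl)propan-1-one (2S,3S enantiomer of the racemate drawn) | COc1ccc(CCC(=O)c2c(O)cc(OC)c3c2O[C@H](c2ccc(O)cc2)[C@H]3C(=O)c2ccc(OC)cc2OC)cc1 | intermediate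
10 | 1-[3-(2,4-dimethoxybenzoyl)-6-hydroxy-2-(4-hydroxyphenyl)-4-methoxy-1-benzofuran-7-yl]-3-(4-methoxyphenyl)propan-1-one | COc1ccc(CCC(=O)c2c(O)cc(OC)c3c(C(=O)c4ccc(OC)cc4OC)c(-c4ccc(O)cc4)oc23)cc1 | intermediate
11 | 1-[3-(2,4-dihydroxybenzoyl)-4,6-dihydroxy-2-(4-hydroxyphenyl)-1-benzofuran-7-yl]-3-(4-hydroxyphenyl)propan-1-one | O=C(CCc1ccc(O)cc1)c1c(O)cc(O)c2c(C(=O)c3ccc(O)cc3O)c(-c3ccc(O)cc3)oc12 | target

Total step count: 6. Longest linear sequence: 5 (steps 1, 2, 4, 5, 6).

Steps most likely to fail

Step 4 (proposed new method).
- What may go wrong: the chalcone-derived radical may dimerise or oligomerise with itself (8–5′, 8–8 or 8–O coupling) faster than 4 captures it. It may also couple through a ring carbon or through oxygen. Electro-generated acid may promote the polarity-normal conjugate addition of 4 to Cβ. The product, which still has a hydroxyl next to a free ring CH, may be oxidised and annulated a second time.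
- Fallback: it uses known palladium chemistry, sets out from 4 and comes back to the route at 11. Mono-iodination of one of the two equivalent ring CH positions (N-iodosuccinimide, MeCN, 0 °C) should give 1-(2,6-dihydroxy-3-iodo-4-methoxyphenyl)-3-(4-methoxyphenyl)propan-1-one F1. Sonogashira coupling with 4-ethynylanisole (PdCl2(PPh3)2, CuI, Et3N, THF, rt) should give the o-alkynylphenol 1-{2,6-dihydroxy-4-methoxy-3-[(4-methoxyphenyl)ethynyl]phenyl}-3-(4-methoxyphenyl)propan-1-one F2. Carbonylative heteroannulation of F2 with 1-iodo-2,4-dimethoxybenzene under CO (1 atm, Pd(PPh3)4, K2CO3, MeCN, 50 °C) proceeds by oxidative addition, CO insertion, anti-oxypalladation of the alkyne by the only phenoxide next to it, and reductive elimination. It should give the fully aromatic 1-[3-(2,4-dimethoxybenzoyl)-6-hydroxy-4-methoxy-2-(4-methoxyphenyl)-1-benzofuran-7-yl]-3-(4-methoxyphenyl)propan-1-one F3. Boron tribromide, used as in step 6, then cleaves its five methyl ethers to give 11.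

Step 5.
- What may go wrong: the quinone may oxidise the free phenols of 9 or of the product (phenoxyl coupling, addition of a phenol to the quinone, over-oxidation of the 4-hydroxyphenyl-benzofuran) instead of cleanly removing the C2 and C3 hydrogens.
- Fallback: it sets out from 9 and comes back at 10. Both phenols are masked (Ac2O, pyridine, cat DMAP, rt) to give the diacetate of 9 F4, so that the quinone can act only as a hydride acceptor at C2–H. Dehydrogenation with DDQ in refluxing 1,4-dioxane should give the benzofuran diacetate F5, and K2CO3 in MeOH at rt removes the acetates to return 10.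

Step 6.
- What may go wrong: cleavage may stall at partially demethylated boron chelates (the two anisole-type ethers remote from a carbonyl are the slowest), or the strongly Lewis-acidic medium may degrade the electron-rich 3-aroylbenzofuran on warming.
- Fallback: it sets out from 10 and comes back at 11. The mechanism is changed from electrophilic activation at oxygen to SN2 attack of a soft nucleophile on the methyl carbons under basic conditions (NaSEt, DMF, 120 °C, then aq HCl). The polyphenolate that builds up is electron-rich and should resist conjugate addition at C2. No new compound is made on the way (F0).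

Further compounds
F1 | step 4 | 1-(2,6-dihydroxy-3-iodo-4-methoxyphenyl)-3-(4-methoxyphenyl)propan-1-one | COc1ccc(CCC(=O)c2c(O)cc(OC)c(I)c2O)cc1
F2 | step 4 | 1-{2,6-dihydroxy-4-methoxy-3-[(4-methoxyphenyl)ethynyl]phenyl}-3-(4-methoxyphenyl)propan-1-one | COc1ccc(CCC(=O)c2c(O)cc(OC)c(C#Cc3ccc(OC)cc3)c2O)cc1
F3 | step 4 | 1-[3-(2,4-dimethoxybenzoyl)-6-hydroxy-4-methoxy-2-(4-methoxyphenyl)-1-benzofuran-7-yl]-3-(4-methoxyphenyl)propan-1-one | COc1ccc(CCC(=O)c2c(O)cc(OC)c3c(C(=O)c4ccc(OC)cc4OC)c(-c4ccc(OC)cc4)oc23)cc1
F4 | step 5 | (±)-trans-4-{6-acetoxy-3-(2,4-dimethoxybenzoyl)-4-methoxy-7-[3-(4-methoxyphenyl)propanoyl]-2,3-dihydro-1-benzofuran-2-yl}phenyl acetate | COc1ccc(CCC(=O)c2c(OC(C)=O)cc(OC)c3c2O[C@H](c2ccc(OC(C)=O)cc2)[C@H]3C(=O)c2ccc(OC)cc2OC)cc1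
F5 | step 5 | 4-{6-acetoxy-3-(2,4-dimethoxybenzoyl)-4-methoxy-7-[3-(4-methoxyphenyl)propanoyl]-1-benzofuran-2-yl}phenyl acetate | COc1ccc(CCC(=O)c2c(OC(C)=O)cc(OC)c3c(C(=O)c4ccc(OC)cc4OC)c(-c4ccc(OC(C)=O)cc4)oc23)cc1
F0 | step 6 | none | none
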